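- At 144 h, my last reading of birch, the very flask asked about, target stood at 26.6% and substrate at 61.9%, much as at 30.0 h.

| setting | birch | oak | flask |
|---|---|---|---|
| substrate | 0.015 M | 0.015 M | 0.015 M |
| reagent | 0.95 equiv | 0.95 equiv | 0.950 equiv |
| free catalyst | 7.7 mol% | 3.9 mol% | 7.7 mol% |
| second catalyst | 0.19 mol% | 0.19 mol% | 0.19 mol% |
| remark | the very flask that is asked about, followed so far | run made earlier |  |
| time |  |  | 8.0 d |

| run | time / h | target / % | substrate / % |
|---|---|---|---|
| birch | 30.0 | 26.0 | 61.8 |
| birch | 60.0 | 26.4 | 61.3 |
| birch | 96.0 | 26.4 | 62.2 |
| birch | 120 | 26.4 | 61.8 |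
| birch | 144 | 26.6 | 61.9 |
| oak | 2.50 | 5.8 | 92.5 |
| oak | 5.00 | 9.9 | 86.1 |
| oak | 8.00 | 13.4 | 80.9 |
| oak | 15.0 | 17.1 | 72.7 |
| oak | 30.0 | 18.2 | 68.7 |

(readings scatter by 0.3 percentage points)

- target that was removed still counts
- "the catalyst" is free catalyst with its forms; second catalyst is a second catalyst
- additions bring no volume worth counting

- Monday's: at 8.0 d add free catalyst, 100% of the amount charged, then wait 2.5 d
- Friday's: at 8.0 d add reagent, 100% of the amount charged, then wait 2.5 d
- Wednesday's: change nothing and wait 2.5 d more
- Sunday's: at 8.0 d take out 90% of the target then present, then wait 2.5 d

- target, in percent of the substrate first charged, at 8.0 d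
- the option that brings most further target ("none" if no option brings more than 2 percentage points) (Monday's / Friday's / Wednesday's / Sunday's / none)
- target present, with what was taken out counted in, in percent of the substrate first charged, after Friday's
- target present, with what was taken out counted in, in percent of the substrate first charged, after Sunday's

- In oak at 30.0 h, the share found neither as substrate nor as target, divided by the substrate still there, came to 0.191; I called this the gap ratio.
- First rung of the ladder: by 5.00 h oak's target had reached half of its last reading, so target's clock ran in hours.
- Second rung: by 15.0 h oak's target had nearly all of that reading, yet its gap ratio was 0.140, lower than the 0.191 of the last reading, so oak's gap was still filling.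
- Third rung: the asked time lay 1.58 powers of ten past oak's half-way mark, and birch had been flat since 30.0 h.
- Birch had twice oak's free catalyst and more target, but its gap ratio of 0.186 matched oak's, so I took the gap for a balance that free catalyst does not shift.
- From the flat birch readings I took 26.4% for target; oak's ratio then gave birch substrate 61.8%, beside the 61.9% read. I committed to no option passing 2 percentage points, loosely.
- The forecast gave 26.5%, 26.6% after Friday's and 26.6% after Sunday's, but chose Monday's: “Fresh catalyst should restart the reaction”. There I parted from it.

    substrate + free catalyst ⇌ free catalyst + intermediate (K = 0.190, k = 58.0 L mol⁻¹ h⁻¹)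
    reagent + second catalyst + intermediate → second catalyst + target (k = 4.60 × 10⁶ L² mol⁻² h⁻¹)
    second catalyst → spent catalyst (k = 0.280 h⁻¹)

- The flask gave 26.4% at 8.0 d, 26.4% after Friday's and 26.4% after Sunday's, with Monday's bringing 0 points, so the best was none. Second catalyst stood at 0% of its charge at 192 h. The gap was the intermediate, in a pre-equilibrium with substrate, so the gap ratio reads c(intermediate)/c(substrate); on this flask it turned target into substrate 61.8%, and the flask held 61.8%. The neighbouring flask, with 0.380 equiv of reagent, gave target 14.4%; the ratio turned that into substrate 71.9% and intermediate 13.7%, and that neighbouring flask held substrate 71.9% and intermediate 13.7%.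

The data stem from a simulated flask with made-up constants, noise included.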